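**Retrosynthetic overview**

1. The target (tetrahydrofuran numbered O1, C2 aryl, C3 CH2OH, C4 benzyl, C5 H2) comes from its C3 carboxylic acid, and this from a bicyclic lactone in which the C3 carbonyl and the benzylic carbon on C4 are tied as a γ-lactone; one hydrogenolysis cuts the benzylic lactone C–O bond and the phenol benzyl ether.
2. The bicyclic lactone comes from a [3+2] cycloaddition of the carbonyl ylide ArCH=O(+)–CH2(−) (atoms C2–O1–C5) to the C3=C4 double bond of an (R)-5-aryl-furan-2(5H)-one; the bonds C5–C4 and C2–C3 and the stereocentres C2, C3 and C4 arise together.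
3. Enabling feature: O1 flanked by C2 and C5 is a carbonyl ylide in disguise, and the cis relation of the C3 and C4 substituents lets them be closed to a five-membered lactone ring whose aryl-bearing benzylic carbon shields one face of the alkene and is erased to CH2 afterwards.
4. The ylide comes from an α-chloro (trimethylsilyl)methyl ether of 3,4,5-trimethoxybenzaldehyde; the butenolide from ring-closing metathesis of an (R)-allylic acrylate, obtained by lipase resolution after vinyl addition to 3-benzyloxy-4,5-dimethoxybenzaldehyde.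
5. Ring order: butenolide ring (metathesis), then tetrahydrofuran ring (cycloaddition), then the lactone ring is opened.

Key step: step 7

Remark on the chemistry: the given SMILES is read as (2R,3S,4S), i.e. 2,3-trans and 3,4-cis on the tetrahydrofuran, and the route is built for this isomer.

**Route**

Step 1
Reactants: 1 3-hydroxy-4,5-dimethoxybenzaldehyde; 2 benzyl bromide
Product: 3 3-(benzyloxy)-4,5-dimethoxybenzaldehyde
Conditions: K2CO3, DMF, rt
Reagents that add atoms: benzyl bromide, BrCc1ccccc1
Why: Williamson ether synthesis (SN2 O-alkylation of the phenoxide); the benzyl ether is chosen because the hydrogenolysis of step 8 removes it together with the lactone tether.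

Step 2
Reactants: 3 3-(benzyloxy)-4,5-dimethoxybenzaldehyde; 4 vinylmagnesium bromide
Product: 5 rac-1-[3-(benzyloxy)-4,5-dimethoxyphenyl]prop-2-en-1-ol
Conditions: CH2=CHMgBr, THF, −78 → 0 °C; aq. NH4Cl
Reagents that add atoms: vinylmagnesium bromide, C=C[Mg]Br
Why: Grignard 1,2-addition to an aromatic aldehyde; the carbinol centre is formed racemic here and is resolved in step 3.

Step 3
Reactants: 5 rac-1-[3-(benzyloxy)-4,5-dimethoxyphenyl]prop-2-en-1-ol; 6 vinyl acrylate
Product: 7 (1R)-1-[3-(benzyloxy)-4,5-dimethoxyphenyl]prop-2-en-1-yl prop-2-enoate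
Conditions: Novozym 435 (immobilised lipase B of Candida antarctica), 6 (3 equiv), BHT (trace), MTBE, 30 °C, stopped near half conversion; the unreacted (S)-alcohol is removed by chromatography
Reagents that add atoms: vinyl acrylate, C=CC(=O)OC=C
Why: Lipase-catalysed kinetic resolution by irreversible transesterification (the vinyl alcohol released tautomerises); the enzyme should acylate the enantiomer that places the aryl group in its large pocket and the vinyl group in its medium pocket, which is the (R)-alcohol, and the acryloyl group needed for step 4 is installed in the same operation.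

Step 4
Reactants: 7 (1R)-1-[3-(benzyloxy)-4,5-dimethoxyphenyl]prop-2-en-1-yl prop-2-enoate
Product: 8 (5R)-5-[3-(benzyloxy)-4,5-dimethoxyphenyl]furan-2(5H)-one
Conditions: second-generation Grubbs catalyst RuCl2(=CHPh)(PCy3)(H2IMes) (5 mol %), CH2Cl2 (high dilution), 40 °C
Reagents that add atoms: none
Why: Ring-closing metathesis of an allyl acrylate to a butenolide, driven by loss of ethene; the neutral conditions should leave the benzylic stereocentre untouched.

Step 5
Reactants: 9 3,4,5-trimethoxybenzaldehyde; 10 (trimethylsilyl)methanol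
Product: 11 5-{bis[(trimethylsilyl)methoxy]methyl}-1,2,3-trimethoxybenzene
Conditions: 10 (2.5 equiv), PPTS (cat.), cyclohexane, reflux, azeotropic removal of water
Reagents that add atoms: (trimethylsilyl)methanol, C[Si](C)(C)CO
Why: Acid-catalysed acetalisation of an aromatic aldehyde with a primary alcohol, pulled to completion by removal of water.

Step 6
Reactants: 11 5-{bis[(trimethylsilyl)methoxy]methyl}-1,2,3-trimethoxybenzene; 12 acetyl chloride
Product: 13 {[chloro(3,4,5-trimethoxyphenyl)methoxy]methyl}trimethylsilane (racemic, moisture-sensitive, used crude)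
Conditions: AcCl (1.5 equiv), CH2Cl2, 0 °C → rt; volatiles and the acetate coproduct removed under high vacuum
Reagents that add atoms: acetyl chloride, CC(=O)Cl
Why: Acetal to α-chloro ether exchange: acetyl chloride acylates one alkoxy group and chloride captures the aryl-stabilised oxocarbenium ion.

Step 7
Reactants: 8 (5R)-5-[3-(benzyloxy)-4,5-dimethoxyphenyl]furan-2(5H)-one; 13 {[chloro(3,4,5-trimethoxyphenyl)methoxy]methyl}trimethylsilane
Product: 15 (3R,3aS,6R,6aR)-3-[3-(benzyloxy)-4,5-dimethoxyphenyl]-6-(3,4,5-trimethoxyphenyl)tetrahydro-1H,3H-furo[3,4-c]furan-1-one, via carbonyl ylide 14 (not isolated)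
Conditions: 13 (3 equiv), CsF (4 equiv, dried), MeCN, 0 °C → rt, 8 as the limiting component
Reagents that add atoms: none
Why: Fluoride attacks silicon of 13 (or of its oxocarbenium chloride ion pair), Me3SiF and chloride depart in a 1,3-elimination, and the non-stabilised carbonyl ylide 14 adds suprafacially across the C3=C4 alkene of 8 in a concerted, asynchronous [3+2] dipolar cycloaddition. The closest known reaction type is the fluoride-induced 1,3-elimination of α-chloroalkyl (trimethylsilyl)methyl ethers to carbonyl ylides and their trapping by electron-poor alkenes to give tetrahydrofurans. The tetrahydrofuran ring is closed by intermolecular [3+2] cycloaddition (4π ylide plus 2π alkene, both new C–C bonds formed on one face of each partner), which can only give a cis fusion to the lactone ring. C3a and C6a of 15 (C4 and C3 of the target) are cis because the alkene is held Z inside the lactone ring, and their absolute configuration follows from addition to the face of 8 opposite its C5 aryl group; C6 (C2 of the target) is set by an exo transition state of the W-shaped ylide, in which its aryl group points away from the lactone carbonyl and ends on the convex face, trans to the C6a–C1 bond. Regioselectivity is needed and should come from the ylide: the unsubstituted CH2 terminus carries the larger HOMO coefficient (the aryl group stabilises the oxocarbenium end) and bonds to the β-carbon of the enoate, which is also the less crowded pairing next to the aryl-bearing C5 of 8. Chemoselectivity of fluoride for silicon over the acidic C5–H of 8 should be secured by the sparingly soluble CsF and the excess of 13.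

Step 8
Reactants: 15 (3R,3aS,6R,6aR)-3-[3-(benzyloxy)-4,5-dimethoxyphenyl]-6-(3,4,5-trimethoxyphenyl)tetrahydro-1H,3H-furo[3,4-c]furan-1-one
Product: 16 (2R,3R,4S)-4-(3-hydroxy-4,5-dimethoxybenzyl)-2-(3,4,5-trimethoxyphenyl)tetrahydrofuran-3-carboxylic acid
Conditions: H2 (1 atm), 10% Pd/C, EtOAc–MeOH, rt, followed closely and stopped when 15 is consumed
Reagents that add atoms: none
Why: Palladium-catalysed hydrogenolysis of benzylic C–O bonds: the lactone C–O bond (carboxylate leaving group) and the phenolic benzyl ether should cleave well before the benzylic C2–O1 ether of the tetrahydrofuran; the lactone benzylic stereocentre becomes CH2, and C2, C3 and C4 are not touched.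

Step 9
Reactants: 16 (2R,3R,4S)-4-(3-hydroxy-4,5-dimethoxybenzyl)-2-(3,4,5-trimethoxyphenyl)tetrahydrofuran-3-carboxylic acid
Product: 17 [(2R,3S,4S)-4-(3-hydroxy-4,5-dimethoxybenzyl)-2-(3,4,5-trimethoxyphenyl)tetrahydrofuran-3-yl]methanol (the target)
Conditions: BH3·THF (4 equiv), THF, 0 °C → rt; MeOH quench
Reagents that add atoms: none
Why: Chemoselective borane reduction of a carboxylic acid through its acyloxyborane; the non-basic conditions should not epimerise C3, and the aryl ethers and the cyclic ether are inert (the C3 descriptor changes from R to S only through the priority change).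

**Compound list**

1 | 3-hydroxy-4,5-dimethoxybenzaldehyde | O=Cc1cc(O)c(OC)c(OC)c1 | starting material
2 | benzyl bromide | BrCc1ccccc1 | starting material
3 | 3-(benzyloxy)-4,5-dimethoxybenzaldehyde | O=Cc1cc(OC)c(OC)c(OCc2ccccc2)c1 | intermediate
4 | vinylmagnesium bromide | C=C[Mg]Br | starting material
5 | rac-1-[3-(benzyloxy)-4,5-dimethoxyphenyl]prop-2-en-1-ol | C=CC(O)c1cc(OC)c(OC)c(OCc2ccccc2)c1 | intermediate
6 | vinyl acrylate | C=CC(=O)OC=C | starting material
7 | (1R)-1-[3-(benzyloxy)-4,5-dimethoxyphenyl]prop-2-en-1-yl prop-2-enoate | C=CC(=O)O[C@@H](c1cc(OC)c(OC)c(OCc2ccccc2)c1)C=C | intermediate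
8 | (5R)-5-[3-(benzyloxy)-4,5-dimethoxyphenyl]furan-2(5H)-one | O=C1O[C@@H](c2cc(OC)c(OC)c(OCc3ccccc3)c2)C=C1 | intermediate
9 | 3,4,5-trimethoxybenzaldehyde | O=Cc1cc(OC)c(OC)c(OC)c1 | starting material
10 | (trimethylsilyl)methanol | C[Si](C)(C)CO | starting material
11 | 5-{bis[(trimethylsilyl)methoxy]methyl}-1,2,3-trimethoxybenzene | COc1cc(C(OC[Si](C)(C)C)OC[Si](C)(C)C)cc(OC)c1OC | intermediate
12 | acetyl chloride | CC(=O)Cl | starting material
13 | {[chloro(3,4,5-trimethoxyphenyl)methoxy]methyl}trimethylsilane (racemic) | COc1cc(C(Cl)OC[Si](C)(C)C)cc(OC)c1OC | intermediate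
14 | carbonyl ylide, (3,4,5-trimethoxybenzylidene)oxonium methylide (not isolated) | COc1cc(C=[O+][CH2-])cc(OC)c1OC | intermediate
15 | (3R,3aS,6R,6aR)-3-[3-(benzyloxy)-4,5-dimethoxyphenyl]-6-(3,4,5-trimethoxyphenyl)tetrahydro-1H,3H-furo[3,4-c]furan-1-one | O=C1O[C@@H](c2cc(OC)c(OC)c(OCc3ccccc3)c2)[C@@H]2CO[C@@H](c3cc(OC)c(OC)c(OC)c3)[C@H]12 | intermediate
16 | (2R,3R,4S)-4-(3-hydroxy-4,5-dimethoxybenzyl)-2-(3,4,5-trimethoxyphenyl)tetrahydrofuran-3-carboxylic acid | COc1cc(C[C@@H]2CO[C@@H](c3cc(OC)c(OC)c(OC)c3)[C@@H]2C(=O)O)cc(O)c1OC | intermediate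
17 | [(2R,3S,4S)-4-(3-hydroxy-4,5-dimethoxybenzyl)-2-(3,4,5-trimethoxyphenyl)tetrahydrofuran-3-yl]methanol | COc1cc(C[C@@H]2CO[C@@H](c3cc(OC)c(OC)c(OC)c3)[C@@H]2CO)cc(O)c1OC | target

**Step count and risks**

Total step count: 9. Longest linear sequence: 7 steps (steps 1, 2, 3, 4, 7, 8, 9).

The three steps most likely to fail:

Step 7. Fluoride may deprotonate the benzylic C5–H of the butenolide instead of attacking silicon, which would racemise the dipolarophile and move its double bond out of conjugation. The cycloaddition may also lose exo or regiochemical control. The fallback sets out from 3 and 9 and returns to the route at 17; it closes the tetrahydrofuran by C2–O1 bond formation instead of cycloaddition.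
- Stobbe condensation of 3 with dimethyl succinate (NaOMe, MeOH, reflux) should give (E)-4-[3-(benzyloxy)-4,5-dimethoxyphenyl]-3-(methoxycarbonyl)but-3-enoic acid F1.
- Asymmetric hydrogenation with [Rh(cod)(Et-DuPhos)]BF4 (H2, MeOH; the ligand antipode that delivers the S acid) should give (3S)-3-[3-(benzyloxy)-4,5-dimethoxybenzyl]-4-methoxy-4-oxobutanoic acid F2.
- Reduction of the ester group of its potassium salt with Ca(BH4)2 (from CaCl2 and NaBH4, EtOH), then acid lactonisation, should give (4S)-4-[3-(benzyloxy)-4,5-dimethoxybenzyl]dihydrofuran-2(3H)-one F3.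
- Enolisation with LiN(iPr)2 (THF, −78 °C) and aldol addition to 9, anti to the benzyl group, should give (3R,4S)-4-[3-(benzyloxy)-4,5-dimethoxybenzyl]-3-[hydroxy(3,4,5-trimethoxyphenyl)methyl]dihydrofuran-2(3H)-one F4; both carbinol epimers are usable.
- LiAlH4 (THF, 0 °C) should give (2S,3S)-2-[3-(benzyloxy)-4,5-dimethoxybenzyl]-3-[hydroxy(3,4,5-trimethoxyphenyl)methyl]butane-1,4-diol F5.
- Camphorsulfonic acid in CH2Cl2 should ionise the benzylic alcohol; the primary hydroxyl of the benzyl-bearing carbon should close the 2,3-trans ring to [(2R,3S,4S)-4-[3-(benzyloxy)-4,5-dimethoxybenzyl]-2-(3,4,5-trimethoxyphenyl)tetrahydrofuran-3-yl]methanol F6.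
- Brief hydrogenolysis of the benzyl ether (H2, 10% Pd/C, EtOAc) should give 17.

Step 8. The hydrogenolysis may run on to the benzylic C2–O1 bond and open the tetrahydrofuran, or stall at the hindered, electron-rich benzylic lactone carbon. The fallback sets out from 15 and returns at 16; it replaces hydrogenolysis of the lactone by substitution and radical reduction.
- SN2 opening of the lactone at its benzylic carbon with NaSePh (from PhSeSePh and NaBH4, DMF, 80 °C) should give, with inversion, (2R,3R,4S)-4-{(S)-[3-(benzyloxy)-4,5-dimethoxyphenyl](phenylselanyl)methyl}-2-(3,4,5-trimethoxyphenyl)tetrahydrofuran-3-carboxylic acid F7.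
- Homolytic reduction of the C–Se bond (Bu3SnH, AIBN, toluene, 80 °C) should give (2R,3R,4S)-4-[3-(benzyloxy)-4,5-dimethoxybenzyl]-2-(3,4,5-trimethoxyphenyl)tetrahydrofuran-3-carboxylic acid F8.
- A short hydrogenolysis that only has to remove the fast-cleaving phenolic benzyl ether (H2, 10% Pd/C, EtOAc) should give 16.

Step 3. The lipase may discriminate the enantiomers poorly or acylate slowly, because the aryl group is bulky and meta-substituted and the acyl donor is an acrylate. The fallback sets out from 3 and returns at 8; it sets the stereocentre by catalytic reduction instead of resolution.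
- Stetter reaction of 3 with methyl acrylate (3-benzyl-5-(2-hydroxyethyl)-4-methylthiazolium chloride, Et3N, EtOH, 80 °C) should give methyl 4-[3-(benzyloxy)-4,5-dimethoxyphenyl]-4-oxobutanoate F9.
- Asymmetric transfer hydrogenation with RuCl[(R,R)-TsDPEN](p-cymene) in HCO2H/Et3N, then TsOH-catalysed lactonisation, should give (5R)-5-[3-(benzyloxy)-4,5-dimethoxyphenyl]dihydrofuran-2(3H)-one F10.
- LiN(iPr)2 (THF, −78 °C) then PhSeBr should give (5R)-5-[3-(benzyloxy)-4,5-dimethoxyphenyl]-3-(phenylselanyl)dihydrofuran-2(3H)-one F11 (C3 epimers).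
- Oxidation with H2O2 (CH2Cl2, 0 °C) and selenoxide syn-elimination should give 8.

Further compounds
F1 | step 7 | (E)-4-[3-(benzyloxy)-4,5-dimethoxyphenyl]-3-(methoxycarbonyl)but-3-enoic acid | COC(=O)/C(CC(=O)O)=C/c1cc(OC)c(OC)c(OCc2ccccc2)c1
F2 | step 7 | (3S)-3-[3-(benzyloxy)-4,5-dimethoxybenzyl]-4-methoxy-4-oxobutanoic acid | COC(=O)[C@H](CC(=O)O)Cc1cc(OC)c(OC)c(OCc2ccccc2)c1
F3 | step 7 | (4S)-4-[3-(benzyloxy)-4,5-dimethoxybenzyl]dihydrofuran-2(3H)-one | O=C1C[C@H](Cc2cc(OC)c(OC)c(OCc3ccccc3)c2)CO1
F4 | step 7 | (3R,4S)-4-[3-(benzyloxy)-4,5-dimethoxybenzyl]-3-[hydroxy(3,4,5-trimethoxyphenyl)methyl]dihydrofuran-2(3H)-one (carbinol centre not defined) | COc1cc(C[C@@H]2COC(=O)[C@H]2C(O)c2cc(OC)c(OC)c(OC)c2)cc(OCc2ccccc2)c1OC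
F5 | step 7 | (2S,3S)-2-[3-(benzyloxy)-4,5-dimethoxybenzyl]-3-[hydroxy(3,4,5-trimethoxyphenyl)methyl]butane-1,4-diol (carbinol centre not defined) | COc1cc(C[C@H](CO)[C@@H](CO)C(O)c2cc(OC)c(OC)c(OC)c2)cc(OCc2ccccc2)c1OC
F6 | step 7 | [(2R,3S,4S)-4-[3-(benzyloxy)-4,5-dimethoxybenzyl]-2-(3,4,5-trimethoxyphenyl)tetrahydrofuran-3-yl]methanol | COc1cc(C[C@@H]2CO[C@@H](c3cc(OC)c(OC)c(OC)c3)[C@@H]2CO)cc(OCc2ccccc2)c1OC
F7 | step 8 | (2R,3R,4S)-4-{(S)-[3-(benzyloxy)-4,5-dimethoxyphenyl](phenylselanyl)methyl}-2-(3,4,5-trimethoxyphenyl)tetrahydrofuran-3-carboxylic acid | c1ccccc1[Se][C@H](c1cc(OC)c(OC)c(OCc2ccccc2)c1)[C@@H]1CO[C@@H](c2cc(OC)c(OC)c(OC)c2)[C@@H]1C(=O)O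
F8 | step 8 | (2R,3R,4S)-4-[3-(benzyloxy)-4,5-dimethoxybenzyl]-2-(3,4,5-trimethoxyphenyl)tetrahydrofuran-3-carboxylic acid | COc1cc(C[C@@H]2CO[C@@H](c3cc(OC)c(OC)c(OC)c3)[C@@H]2C(=O)O)cc(OCc2ccccc2)c1OC
F9 | step 3 | methyl 4-[3-(benzyloxy)-4,5-dimethoxyphenyl]-4-oxobutanoate | COC(=O)CCC(=O)c1cc(OC)c(OC)c(OCc2ccccc2)c1
F10 | step 3 | (5R)-5-[3-(benzyloxy)-4,5-dimethoxyphenyl]dihydrofuran-2(3H)-one | O=C1O[C@@H](c2cc(OC)c(OC)c(OCc3ccccc3)c2)CC1
F11 | step 3 | (5R)-5-[3-(benzyloxy)-4,5-dimethoxyphenyl]-3-(phenylselanyl)dihydrofuran-2(3H)-one (C3 epimers) | O=C1O[C@@H](c2cc(OC)c(OC)c(OCc3ccccc3)c2)CC1[Se]c1ccccc1
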